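**Retrosynthetic overview**

- The target is reached by hydrogenolysis of its bis(benzyl ether), a trans-3,4-dibenzyl-γ-butyrolactone.
- The lactone is the only ring and is closed in the key step. The strategy rests on C5–O1 being an unsubstituted O–CH2 unit (formaldehyde), while C2–C3–C4 is a masked α,β-disubstituted enal: C3 carries the 4-hydroxy-3-methoxybenzyl arm and C4 the 3-hydroxy-4-methoxybenzyl arm. A chiral carbene joins the two in a [3+2] homoenolate annulation that forms C4–C5 and C2–O1.
- The enal comes from the (E)-enoate by reduction and allylic oxidation. The enoate comes from a Wittig union of an α-benzylated stabilised ylide (C2, C3 and the vanillyl arm) with an arylacetaldehyde (C4 and the isovanillyl arm).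
- The ylide is made from O-benzylvanillyl bromide and ethyl (triphenylphosphoranylidene)acetate; the arylacetaldehyde from O-benzylisovanillin by one-carbon homologation.

Key step: step 8

Assumption: the precatalyst is 2-mesityl-5a,10b-dihydro-4H,6H-indeno[2,1-b][1,2,4]triazolo[4,3-d][1,4]oxazin-2-ium chloride, used as whichever antipode, (5aS,10bR) or (5aR,10bS), gives the 4R lactone in a pilot run; the sense of induction cannot be assigned in advance for this new substrate class.

**Route**

Step 1
Reactants: 1 [4-(benzyloxy)-3-methoxyphenyl]methanol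
Product: 2 1-(benzyloxy)-4-(bromomethyl)-2-methoxybenzene (O-benzylvanillyl bromide)
Conditions: PBr3 (0.4 equiv), Et2O, 0 °C; used without storage
Reagents that add atoms: phosphorus tribromide, BrP(Br)Br
Why: Bromodehydroxylation of an electron-rich benzylic alcohol with PBr3 is fast at 0 °C and leaves the aryl benzyl and methyl ethers untouched.

Step 2
Reactants: 2 O-benzylvanillyl bromide; 3 ethyl (triphenylphosphoranylidene)acetate
Product: 5 ethyl 3-[4-(benzyloxy)-3-methoxyphenyl]-2-(triphenylphosphoranylidene)propanoate, via alkylated phosphonium bromide 4 (not isolated)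
Conditions: EtOAc, reflux; then aq. NaOH (1 M), CH2Cl2, RT
Reagents that add atoms: none
Why: C-alkylation of a stabilised phosphorus ylide by a reactive benzylic bromide gives the phosphonium salt, whose remaining α-hydrogen is removed by aqueous hydroxide to give the α-substituted stabilised ylide.

Step 3
Reactants: 6 3-(benzyloxy)-4-methoxybenzaldehyde; 7 (methoxymethyl)triphenylphosphonium chloride
Product: 8 2-(benzyloxy)-1-methoxy-4-(2-methoxyethenyl)benzene (E/Z mixture)
Conditions: KOt-Bu, THF, 0 °C to RT
Reagents that add atoms: none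
Why: Wittig methoxymethylenation of an aromatic aldehyde with the ylide formed in the flask is a standard one-carbon homologation, and the alkene geometry is irrelevant because both isomers hydrolyse to the same aldehyde.

Step 4
Reactants: 8 aryl enol ether
Product: 9 [3-(benzyloxy)-4-methoxyphenyl]acetaldehyde
Conditions: aq. HCl (2 M), THF, 50 °C; used crude at once
Reagents that add atoms: water, O
Why: Acid-catalysed enol ether hydrolysis (C-protonation, then collapse of the hemiacetal) unmasks the homologated aldehyde, and the aryl benzyl ether is stable to dilute acid.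

Step 5
Reactants: 9 arylacetaldehyde; 5 α-benzylated ylide
Product: 10 ethyl (E)-2-[4-(benzyloxy)-3-methoxybenzyl]-4-[3-(benzyloxy)-4-methoxyphenyl]but-2-enoate
Conditions: CH2Cl2, RT to 40 °C
Reagents that add atoms: none
Why: Wittig olefination with a stabilised α-substituted ylide under neutral, salt-free conditions should place the ester trans to the new CH2Ar arm (E), and the absence of base avoids enolisation of 9 and migration of the double bond towards the arene.

Step 6
Reactants: 10 (E)-enoate
Product: 11 (E)-2-[4-(benzyloxy)-3-methoxybenzyl]-4-[3-(benzyloxy)-4-methoxyphenyl]but-2-en-1-ol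
Conditions: i-Bu2AlH (2.5 equiv), CH2Cl2, −78 °C; aq. Rochelle salt
Reagents that add atoms: none
Why: 1,2-Reduction of the conjugated ester with i-Bu2AlH at low temperature gives the allylic alcohol without touching the alkene geometry or the benzyl ethers.

Step 7
Reactants: 11 allylic alcohol
Product: 12 (E)-2-[4-(benzyloxy)-3-methoxybenzyl]-4-[3-(benzyloxy)-4-methoxyphenyl]but-2-enal
Conditions: activated MnO2 (15 equiv), CH2Cl2, RT
Reagents that add atoms: none
Why: Heterogeneous MnO2 oxidation is selective for the allylic alcohol and is neutral, so the E geometry is kept and the double bond is not shifted into conjugation with the arene.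

Step 8
Reactants: 12 (E)-enal; 13 formaldehyde
Product: 15 (3R,4R)-3-[4-(benzyloxy)-3-methoxybenzyl]-4-[3-(benzyloxy)-4-methoxybenzyl]dihydrofuran-2(3H)-one, via (3S,4R)-cis lactone 14 (not isolated)
Conditions: paraformaldehyde (fourfold excess) as the formaldehyde source, chiral N-mesityl indeno-triazolo-oxazinium chloride (20 mol%), i-Pr2NEt (40 mol%), MS 4A, THF, 40 °C; filter, evaporate; then DBU (30 mol%), toluene, 80 °C
Reagents that add atoms: none
Why: Proposed new method: the carbene adds to the formyl carbon of 12 and proton transfer gives the conjugated dienaminol, a homoenolate whose β-carbon (the future C4) adds to monomeric formaldehyde released from the polymer to form C4–C5; C-protonation of the resulting enol azolium at C3 gives an acyl azolium, which the C5 alkoxide attacks to form C2–O1 and release the carbene. The closest known reaction type is the carbene-catalysed homoenolate [3+2] annulation of β-aryl enals with aromatic aldehydes or activated ketones to γ-butyrolactones; formaldehyde as acceptor and an α-branched, β-alkyl enal as donor are both untested. The lactone closes by a 5-exo-trig acyl substitution on the acyl azolium. C4 is fixed by the catalyst, whose indane unit blocks one face of the dienaminol derived from the geometrically pure E-enal, whereas C3 comes from a protonation that is not expected to be selective and is therefore converged afterwards, by DBU enolisation of the crude lactone freed of formaldehyde, on the trans (3R) isomer favoured by the neighbouring C4 benzyl group. The step needs β-carbon rather than acyl-carbon reactivity and an intact γ-CH2: the N-mesityl group and the α-benzyl branch crowd the acyl-anion carbon, formaldehyde is the one acceptor small enough to reach the hindered β-carbon, and the weak amine base generates the carbene without deprotonating the benzylic γ-position.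

Step 9
Reactants: 15 trans-bis(benzyl ether) lactone
Product: 16 (3R,4R)-3-(4-hydroxy-3-methoxybenzyl)-4-(3-hydroxy-4-methoxybenzyl)dihydrofuran-2(3H)-one
Conditions: H2 (1 atm), Pd/C (10%), EtOAc–MeOH, RT
Reagents that add atoms: none
Why: Hydrogenolysis of the two aryl benzyl ethers over Pd/C leaves the lactone, the benzylic C–C bonds and both sp3 stereocentres untouched.

**Compound list**

1 | [4-(benzyloxy)-3-methoxyphenyl]methanol (O-benzylvanillyl alcohol) | COc1cc(CO)ccc1OCc1ccccc1 | starting material
2 | 1-(benzyloxy)-4-(bromomethyl)-2-methoxybenzene | COc1cc(CBr)ccc1OCc1ccccc1 | intermediate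
3 | ethyl (triphenylphosphoranylidene)acetate | CCOC(=O)C=P(c1ccccc1)(c1ccccc1)c1ccccc1 | starting material
4 | {3-[4-(benzyloxy)-3-methoxyphenyl]-1-ethoxy-1-oxopropan-2-yl}triphenylphosphonium bromide | CCOC(=O)C(Cc1ccc(OCc2ccccc2)c(OC)c1)[P+](c1ccccc1)(c1ccccc1)c1ccccc1.[Br-] | intermediate (not isolated)
5 | ethyl 3-[4-(benzyloxy)-3-methoxyphenyl]-2-(triphenylphosphoranylidene)propanoate | CCOC(=O)C(Cc1ccc(OCc2ccccc2)c(OC)c1)=P(c1ccccc1)(c1ccccc1)c1ccccc1 | intermediate
6 | 3-(benzyloxy)-4-methoxybenzaldehyde (O-benzylisovanillin) | COc1ccc(C=O)cc1OCc1ccccc1 | starting material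
7 | (methoxymethyl)triphenylphosphonium chloride | COC[P+](c1ccccc1)(c1ccccc1)c1ccccc1.[Cl-] | starting material
8 | 2-(benzyloxy)-1-methoxy-4-(2-methoxyethenyl)benzene, E/Z mixture | COC=Cc1ccc(OC)c(OCc2ccccc2)c1 | intermediate
9 | [3-(benzyloxy)-4-methoxyphenyl]acetaldehyde | O=CCc1ccc(OC)c(OCc2ccccc2)c1 | intermediate
10 | ethyl (E)-2-[4-(benzyloxy)-3-methoxybenzyl]-4-[3-(benzyloxy)-4-methoxyphenyl]but-2-enoate | CCOC(=O)/C(Cc1ccc(OCc2ccccc2)c(OC)c1)=C/Cc1ccc(OC)c(OCc2ccccc2)c1 | intermediate
11 | (E)-2-[4-(benzyloxy)-3-methoxybenzyl]-4-[3-(benzyloxy)-4-methoxyphenyl]but-2-en-1-ol | OC/C(Cc1ccc(OCc2ccccc2)c(OC)c1)=C/Cc1ccc(OC)c(OCc2ccccc2)c1 | intermediate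
12 | (E)-2-[4-(benzyloxy)-3-methoxybenzyl]-4-[3-(benzyloxy)-4-methoxyphenyl]but-2-enal | O=C/C(Cc1ccc(OCc2ccccc2)c(OC)c1)=C/Cc1ccc(OC)c(OCc2ccccc2)c1 | intermediate
13 | formaldehyde (supplied as paraformaldehyde) | C=O | starting material
14 | (3S,4R)-3-[4-(benzyloxy)-3-methoxybenzyl]-4-[3-(benzyloxy)-4-methoxybenzyl]dihydrofuran-2(3H)-one (cis) | COc1ccc(C[C@H]2COC(=O)[C@H]2Cc2ccc(OCc3ccccc3)c(OC)c2)cc1OCc1ccccc1 | intermediate (not isolated)
15 | (3R,4R)-3-[4-(benzyloxy)-3-methoxybenzyl]-4-[3-(benzyloxy)-4-methoxybenzyl]dihydrofuran-2(3H)-one (trans) | COc1ccc(C[C@H]2COC(=O)[C@@H]2Cc2ccc(OCc3ccccc3)c(OC)c2)cc1OCc1ccccc1 | intermediate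
16 | (3R,4R)-3-(4-hydroxy-3-methoxybenzyl)-4-(3-hydroxy-4-methoxybenzyl)dihydrofuran-2(3H)-one | COc1ccc(C[C@H]2COC(=O)[C@@H]2Cc2ccc(O)c(OC)c2)cc1O | target

**Step count**

Total steps: 9. Longest linear sequence: 7 steps (1 → 2 → 5 → 10 → 11 → 12 → 15 → 16; the branch from 6 is equally long).

**Steps most likely to fail**

Step 8. Several processes could defeat it:
- the carbene may be consumed by self-condensation of formaldehyde;
- the dienaminol may react through its acyl carbon (hydroxymethylation) or be protonated at the β-carbon;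
- facial discrimination at C4 may be poor.

The fallback uses known chemistry, sets out from aldehyde 6 and bromide 2, and returns at 15. Stobbe condensation of 6 with dimethyl succinate (NaOMe, MeOH, reflux) should give (E)-4-[3-(benzyloxy)-4-methoxyphenyl]-3-(methoxycarbonyl)but-3-enoic acid F1. Asymmetric hydrogenation with [Rh(cod)2]BF4 and a Me-DuPhos ligand of the antipode that gives the R acid (H2, MeOH) should give (R)-4-[3-(benzyloxy)-4-methoxyphenyl]-3-(methoxycarbonyl)butanoic acid F2. Reduction of the ester in the potassium carboxylate with Ca(BH4)2 (from CaCl2 and NaBH4, EtOH), then acidification, should give (R)-4-[3-(benzyloxy)-4-methoxybenzyl]dihydrofuran-2(3H)-one F3. Its lithium enolate (LiHMDS, THF, −78 °C) should be alkylated by bromide 2 on the face trans to the C4 substituent, giving 15.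

Step 5. Self-aldol condensation of the enolisable aldehyde 9 may outrun a slow olefination by the hindered ylide, or the new double bond may migrate towards the arene. The fallback avoids the arylacetaldehyde, sets out from ylide 5 and returns at 10. Wittig reaction of 5 with chloroacetaldehyde (CH2Cl2, RT) should give ethyl (E)-2-[4-(benzyloxy)-3-methoxybenzyl]-4-chlorobut-2-enoate F4. Suzuki–Miyaura coupling of this allylic chloride with commercial [3-(benzyloxy)-4-methoxyphenyl]boronic acid (Pd(PPh3)4, K2CO3, toluene–water, 80 °C) should attach the aryl group at the unhindered CH2 terminus and give 10.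

Step 4. Acid-promoted self-condensation or polymerisation of the arylacetaldehyde may occur during enol ether hydrolysis. The fallback sets out from aldehyde 6 and returns at 9 under neutral conditions. Wittig methylenation of 6 (Ph3PCH3Br, KOt-Bu, THF) should give 2-(benzyloxy)-4-ethenyl-1-methoxybenzene F5. Hydroboration–oxidation (9-BBN, THF; then NaOH, H2O2) should give 2-[3-(benzyloxy)-4-methoxyphenyl]ethan-1-ol F6. Dess–Martin periodinane (NaHCO3, CH2Cl2, RT) should give 9.

**Further compounds**

F1 | step 8 | (E)-4-[3-(benzyloxy)-4-methoxyphenyl]-3-(methoxycarbonyl)but-3-enoic acid | COC(=O)/C(CC(=O)O)=C/c1ccc(OC)c(OCc2ccccc2)c1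
F2 | step 8 | (R)-4-[3-(benzyloxy)-4-methoxyphenyl]-3-(methoxycarbonyl)butanoic acid | COc1ccc(C[C@H](CC(=O)O)C(=O)OC)cc1OCc1ccccc1
F3 | step 8 | (R)-4-[3-(benzyloxy)-4-methoxybenzyl]dihydrofuran-2(3H)-one | COc1ccc(C[C@H]2COC(=O)C2)cc1OCc1ccccc1
F4 | step 5 | ethyl (E)-2-[4-(benzyloxy)-3-methoxybenzyl]-4-chlorobut-2-enoate | CCOC(=O)/C(Cc1ccc(OCc2ccccc2)c(OC)c1)=C/CCl
F5 | step 4 | 2-(benzyloxy)-4-ethenyl-1-methoxybenzene | C=Cc1ccc(OC)c(OCc2ccccc2)c1
F6 | step 4 | 2-[3-(benzyloxy)-4-methoxyphenyl]ethan-1-ol | OCCc1ccc(OC)c(OCc2ccccc2)c1
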